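A small charge of capture agent went into each flask, and I wanted to know how much of the substrate it could hold away from the product.

    substrate ⇌ product (k1 = 0.062 /s, Ea1 = 79.0 kJ/mol)
    capture agent + intermediate A → trapped intermediate (k2 = 27 /M/s, Ea2 = 50.0 kJ/mol)
    intermediate A ⇌ product (K3 = 4.8, k3 = 0.0060 /s, Ea3 = 95.0 kJ/mol, ΔH3 = 7.00 kJ/mol)
    intermediate B ⇌ intermediate C (K4 = 1.4, k4 = 0.052 /s, Ea4 = 68.0 kJ/mol, ΔH4 = −57.0 kJ/mol)
    substrate → intermediate B (k5 = 0.016 /s, Ea5 = 86.0 kJ/mol)
    substrate ⇌ intermediate A (K6 = 0.38, k6 = 0.015 /s, Ea6 = 93.0 kJ/mol, ΔH6 = 17.0 kJ/mol)
    (constants at 25 °C)

in all of them: substrate 0.0010 M; capture agent 0.100 mM; time 3.0 min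
- winter: temperature 25 °C
- noon: temperature 10 °C
- dusk: temperature 40 °C
- autumn: temperature −5 °C

- the constants hold at 25 °C; other temperatures follow from the activation energies and enthalpies

- the flask that comes out highest in amount of product, in percent of the substrate charged, or "all alike" when all lie within 1.5 percentage points (winter / noon / dusk / autumn / all alike)
- product at the end, in percent of the substrate charged, winter
- product at the end, in percent of the substrate charged, noon
- product at the end, in percent of the substrate charged, dusk
- product at the end, in percent of the substrate charged, autumn

I began with the balance of the capture agent. At 0.100 mM against 1 mM of substrate it was charged in the smaller amount, which made it the limiting reagent of the trapping step. Each capture agent that reacted took one intermediate A and became one trapped intermediate, so [capture agent] + [trapped intermediate] stayed at 0.100 mM. I set this out for the start and for the extreme case of a full trap: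

| | at the start | trap full |
|---|---|---|
| [capture agent] | 0.100 mM | 0 mM |
| [trapped intermediate] | 0 mM | 0.100 mM |
| other forms of the substrate charge | 1 mM | 0.900 mM |

The first two rows read as one: what the capture agent lost, the trapped intermediate gained. The third row then showed what the trap could do to the substrate, since even a full trap left 0.900 mM in the other forms. So I named the charge of capture agent over the charge of substrate the capture ceiling, 10.0%: the largest part of the substrate charge that can stand as trapped intermediate. No temperature enters it. The balance also gave a rule for any moment: trapped intermediate, in percent of the substrate charged, equals the ceiling times the fraction of capture agent consumed.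

My reckoning stopped there. It bounded the trap at 10.0% but gave no figure for product and no ranking of the flasks.

The forecast did commit itself. It named noon as highest, with 37.5% (35% to 40%) for noon, 22.9% (21% to 25%) for winter, 20.5% (19% to 22%) for autumn and 2.7% (2% to 3.5%) for dusk. Its grounds were that “warm flasks form product and then lose it, while the coldest flask has not yet had time to form it”, and it held the effect of the capture agent to be minor. These numbers are the forecast's own and do not come from my balance.

Noon came out highest at 37.5%, with winter at 22.9%, autumn at 20.4% and dusk at 2.69%, so the forecast held. In noon, capture charges from 0.0125 mM to 0.80 mM, at least, kept that product figure within 5 points of itself. The lead of noon over winter, 15 percentage points, is wider than the ceiling of 10.0%. Noon kept 90% of its capture agent, so the rule gives 1.01% of the substrate charge as trapped intermediate. Dusk kept 67%, so the rule gives 3.30% there, in a flask that ended with 2.69% product.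

The numbers are made up; the flask was simulated.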